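**Plan**
- The target is an achiral tridepside: ring C is the 2-methoxy-6-methylbenzoic acid ring (unprimed locants), ring B the central ring (primed), ring A the terminal 2,4-dihydroxy-6-methylbenzoyl ring (double-primed). There is no stereocentre to set.
- Retrosynthesis: the C4''–O bond of ring A is cut back to C–H first, then the ring A–ring B ester C(=O)–O bond, then the ring B–ring C ester C(=O)–O bond. Two methoxymethyl ethers and a tert-butyl ester are the last groups removed in the forward sense.
- Forward: 2,4-dihydroxy-6-methylbenzaldehyde gives, through one common 4-O-benzyl ether, the ring C phenol and the ring B acid. These are esterified, debenzylated and acylated with methoxymethyl-protected 6-methylsalicylic acid (ring A).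
- Enabling feature: in the 4''-deoxy tridepside, C4''–H of ring A is the only aromatic C–H whose two neighbouring ring carbons (C3'', C5'') both carry hydrogen. Every C–H of rings B and C sits between two substituents, so a sterically governed borylation–oxidation can place the last hydroxyl at C4''.

Key step: step 13

Assumption: 2,4-dihydroxy-6-methylbenzaldehyde, 6-methylsalicylic acid and bis(pinacolato)diboron are taken as purchasable.
Abbreviations: MOM = methoxymethyl; DCC = N,N'-dicyclohexylcarbodiimide; DMAP = 4-(dimethylamino)pyridine; dtbpy = 4,4'-di-tert-butyl-2,2'-bipyridine; B2pin2 = bis(pinacolato)diboron.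

**Ring C phenol**

Step 1
Reactants: 1 2,4-dihydroxy-6-methylbenzaldehyde
Product: 2 4-(benzyloxy)-2-hydroxy-6-methylbenzaldehyde
Conditions: BnBr (1.05 equiv), K2CO3, acetone, rt
Reagents that add atoms: benzyl bromide, BrCc1ccccc1
Why: Williamson etherification; the 2-OH is held in a hydrogen bond to the formyl group and is less acidic, so one equivalent of benzyl bromide should alkylate the 4-OH selectively.

Step 2
Reactants: 2 4-(benzyloxy)-2-hydroxy-6-methylbenzaldehyde
Product: 3 4-(benzyloxy)-2-methoxy-6-methylbenzaldehyde
Conditions: MeI, K2CO3, DMF, rt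
Reagents that add atoms: iodomethane, CI
Why: Williamson O-methylation of the remaining chelated phenol, which should proceed in a dipolar aprotic solvent once the 4-OH is blocked.

Step 3
Reactants: 3 4-(benzyloxy)-2-methoxy-6-methylbenzaldehyde
Product: 4 4-(benzyloxy)-2-methoxy-6-methylbenzoic acid
Conditions: NaClO2, NaH2PO4, 2-methyl-2-butene, t-BuOH/THF/H2O, 0 °C to rt
Reagents that add atoms: sodium chlorite, [Na+].[O-]Cl=O
Why: Pinnick oxidation takes the aryl aldehyde to the acid under buffered conditions, with 2-methyl-2-butene consuming the hypochlorous acid that could otherwise chlorinate the electron-rich ring.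

Step 4
Reactants: 4 4-(benzyloxy)-2-methoxy-6-methylbenzoic acid
Product: 5 tert-butyl 4-(benzyloxy)-2-methoxy-6-methylbenzoate
Conditions: Me2NCH(Ot-Bu)2, toluene, 85 °C
Reagents that add atoms: N,N-dimethylformamide di-tert-butyl acetal, CN(C)C(OC(C)(C)C)OC(C)(C)C
Why: Esterification with a formamide acetal; the carboxylate is alkylated on oxygen by the tert-butyl fragment released from the protonated acetal, so the two ortho substituents that block attack at the carbonyl carbon do not interfere.

Step 5
Reactants: 5 tert-butyl 4-(benzyloxy)-2-methoxy-6-methylbenzoate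
Product: 6 tert-butyl 4-hydroxy-2-methoxy-6-methylbenzoate
Conditions: H2 (1 atm), 10% Pd/C, EtOAc, rt
Reagents that add atoms: none
Why: Hydrogenolysis of the aryl benzyl ether frees the 4-OH, while the tert-butyl ester and the methyl ether are inert.

**Ring B acid and the ring B–ring C ester**

Step 6
Reactants: 2 4-(benzyloxy)-2-hydroxy-6-methylbenzaldehyde
Product: 7 4-(benzyloxy)-2-(methoxymethoxy)-6-methylbenzaldehyde
Conditions: NaH, DMF, 0 °C; MOMCl, 0 °C to rt
Reagents that add atoms: chloromethyl methyl ether, COCCl
Why: Williamson-type O-alkylation of the phenoxide generated with NaH gives the methoxymethyl acetal; the aldehyde has no enolisable hydrogen and should be untouched.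

Step 7
Reactants: 7 4-(benzyloxy)-2-(methoxymethoxy)-6-methylbenzaldehyde
Product: 8 4-(benzyloxy)-2-(methoxymethoxy)-6-methylbenzoic acid
Conditions: NaClO2, NaH2PO4, 2-methyl-2-butene, t-BuOH/THF/H2O, 0 °C to rt
Reagents that add atoms: sodium chlorite, [Na+].[O-]Cl=O
Why: Pinnick oxidation at about pH 4 should leave the methoxymethyl and benzyl ethers intact and deliver the ring B acid.

Step 8
Reactants: 8 4-(benzyloxy)-2-(methoxymethoxy)-6-methylbenzoic acid; 6 tert-butyl 4-hydroxy-2-methoxy-6-methylbenzoate
Product: 9 tert-butyl 4-{[4-(benzyloxy)-2-(methoxymethoxy)-6-methylbenzoyl]oxy}-2-methoxy-6-methylbenzoate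
Conditions: DCC, DMAP (0.3 equiv), CH2Cl2, 0 °C to rt
Reagents that add atoms: none
Why: Steglich esterification; the acylpyridinium formed from the O-acylisourea and DMAP acylates the phenol under neutral conditions that suit a di-ortho-substituted acid carrying acid-labile groups.

Step 9
Reactants: 9 tert-butyl 4-{[4-(benzyloxy)-2-(methoxymethoxy)-6-methylbenzoyl]oxy}-2-methoxy-6-methylbenzoate
Product: 10 tert-butyl 4-{[4-hydroxy-2-(methoxymethoxy)-6-methylbenzoyl]oxy}-2-methoxy-6-methylbenzoate
Conditions: H2 (1 atm), 10% Pd/C, EtOAc, rt
Reagents that add atoms: none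
Why: Hydrogenolysis of the benzyl ether; the aryl ester, methoxymethyl ether and tert-butyl ester are stable to H2 over Pd/C, and this removes the last benzyl C–H bonds before the iridium step.

**Ring A acid and the tridepside**

Step 10
Reactants: 11 2-hydroxy-6-methylbenzoic acid (6-methylsalicylic acid)
Product: 12 methoxymethyl 2-(methoxymethoxy)-6-methylbenzoate
Conditions: NaH (2.2 equiv), DMF, 0 °C; MOMCl (2.4 equiv), 0 °C to rt
Reagents that add atoms: chloromethyl methyl ether, COCCl
Why: Double O-alkylation of the dianion (carboxylate and phenoxide) with chloromethyl methyl ether installs the ester and the ether in one operation.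

Step 11
Reactants: 12 methoxymethyl 2-(methoxymethoxy)-6-methylbenzoate
Product: 13 2-(methoxymethoxy)-6-methylbenzoic acid
Conditions: LiOH, THF/MeOH/H2O, rt; then 1 M HCl to pH 4, 0 °C
Reagents that add atoms: lithium hydroxide, [Li+].[OH-]
Why: Saponification; the methoxymethyl ester is an acyl acetal that hydroxide cleaves at room temperature, whereas the aryl methoxymethyl ether is stable to base and to the brief cold acidification.

Step 12
Reactants: 13 2-(methoxymethoxy)-6-methylbenzoic acid; 10 tert-butyl 4-{[4-hydroxy-2-(methoxymethoxy)-6-methylbenzoyl]oxy}-2-methoxy-6-methylbenzoate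
Product: 14 tert-butyl 2-methoxy-4-{[2-(methoxymethoxy)-4-{[2-(methoxymethoxy)-6-methylbenzoyl]oxy}-6-methylbenzoyl]oxy}-6-methylbenzoate (4''-deoxy tridepside)
Conditions: DCC, DMAP (0.3 equiv), CH2Cl2, 0 °C to rt
Reagents that add atoms: none
Why: Steglich esterification of the ring B phenol as in step 8; the existing depside ester is shielded by its two ortho substituents against acyl transfer.

**C4'' oxygenation and deprotection**

Step 13
Reactants: 14 4''-deoxy tridepside bis(methoxymethyl) ether tert-butyl ester; 15 bis(pinacolato)diboron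
Product: 17 tert-butyl 4-{[4-{[4-hydroxy-2-(methoxymethoxy)-6-methylbenzoyl]oxy}-2-(methoxymethoxy)-6-methylbenzoyl]oxy}-2-methoxy-6-methylbenzoate (4''-hydroxy tridepside), via C4''-pinacolboronate 16 (not isolated)
Conditions: [Ir(OMe)(cod)]2 (2.5 mol%), dtbpy (5 mol%), B2pin2 (1.0 equiv), THF, 70 °C; then NaBO3·4H2O, THF/H2O, rt
Reagents that add atoms: NaBO3·4H2O (sodium perborate tetrahydrate), [Na+].[O-]OB=O.O.O.O.O
Why: [Ir(OMe)(cod)]2, dtbpy and B2pin2 form the trivalent iridium tris(boryl) complex (dtbpy)Ir(Bpin)3, which cleaves an aromatic C–H bond by oxidative addition and releases arylboronate 16 by C–B reductive elimination; the peroxoborate anion then adds to boron, the aryl group shifts from boron to oxygen (1,2-migration), and hydrolysis of the borate ester frees the phenol. The closest known reaction type is the sterically controlled iridium-catalysed arene C–H borylation with one-pot oxidation of the boronate to a phenol, a known sequence applied here to a new substrate. No ring is closed and no stereocentre is formed. The step needs site selectivity among seven aromatic C–H bonds: this catalyst does not borylate next to a substituent, C3''–H and C5''–H each have one ortho substituent, the four C–H bonds of rings B and C have two, and only C4''–H has none. Methoxymethyl and tert-butyl groups offer no aromatic C–H bond, and the benzyl groups were removed beforehand, so no protecting group competes. The aryl esters should survive the mildly basic oxidation at room temperature because each carbonyl is shielded by two ortho substituents.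

Step 14
Reactants: 17 4''-hydroxy tridepside bis(methoxymethyl) ether tert-butyl ester
Product: 18 4-{[4-{[2,4-dihydroxy-6-methylbenzoyl]oxy}-2-hydroxy-6-methylbenzoyl]oxy}-2-methoxy-6-methylbenzoic acid (CNP0283563.0)
Conditions: CF3CO2H/CH2Cl2 (1:3), 0 °C to rt
Reagents that add atoms: none
Why: Acidolysis; protonation cleaves both methoxymethyl acetals through the oxocarbenium ion and the tert-butyl ester through the tert-butyl cation, while the aryl esters and the methyl ether are stable to anhydrous acid.

**Compound list**

1 | 2,4-dihydroxy-6-methylbenzaldehyde | Cc1cc(O)cc(O)c1C=O | starting material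
2 | 4-(benzyloxy)-2-hydroxy-6-methylbenzaldehyde | Cc1cc(OCc2ccccc2)cc(O)c1C=O | intermediate
3 | 4-(benzyloxy)-2-methoxy-6-methylbenzaldehyde | COc1cc(OCc2ccccc2)cc(C)c1C=O | intermediate
4 | 4-(benzyloxy)-2-methoxy-6-methylbenzoic acid | COc1cc(OCc2ccccc2)cc(C)c1C(=O)O | intermediate
5 | tert-butyl 4-(benzyloxy)-2-methoxy-6-methylbenzoate | COc1cc(OCc2ccccc2)cc(C)c1C(=O)OC(C)(C)C | intermediate
6 | tert-butyl 4-hydroxy-2-methoxy-6-methylbenzoate (ring C phenol) | COc1cc(O)cc(C)c1C(=O)OC(C)(C)C | intermediate
7 | 4-(benzyloxy)-2-(methoxymethoxy)-6-methylbenzaldehyde | COCOc1cc(OCc2ccccc2)cc(C)c1C=O | intermediate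
8 | 4-(benzyloxy)-2-(methoxymethoxy)-6-methylbenzoic acid (ring B acid) | COCOc1cc(OCc2ccccc2)cc(C)c1C(=O)O | intermediate
9 | tert-butyl 4-{[4-(benzyloxy)-2-(methoxymethoxy)-6-methylbenzoyl]oxy}-2-methoxy-6-methylbenzoate | COCOc1cc(OCc2ccccc2)cc(C)c1C(=O)Oc1cc(C)c(C(=O)OC(C)(C)C)c(OC)c1 | intermediate
10 | tert-butyl 4-{[4-hydroxy-2-(methoxymethoxy)-6-methylbenzoyl]oxy}-2-methoxy-6-methylbenzoate (ring B–ring C phenol) | COCOc1cc(O)cc(C)c1C(=O)Oc1cc(C)c(C(=O)OC(C)(C)C)c(OC)c1 | intermediate
11 | 2-hydroxy-6-methylbenzoic acid (6-methylsalicylic acid) | Cc1cccc(O)c1C(=O)O | starting material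
12 | methoxymethyl 2-(methoxymethoxy)-6-methylbenzoate | COCOc1cccc(C)c1C(=O)OCOC | intermediate
13 | 2-(methoxymethoxy)-6-methylbenzoic acid (ring A acid) | COCOc1cccc(C)c1C(=O)O | intermediate
14 | 4''-deoxy tridepside, bis(methoxymethyl) ether, tert-butyl ester | COCOc1cccc(C)c1C(=O)Oc1cc(C)c(C(=O)Oc2cc(C)c(C(=O)OC(C)(C)C)c(OC)c2)c(OCOC)c1 | intermediate
15 | bis(pinacolato)diboron | CC1(C)OB(B2OC(C)(C)C(C)(C)O2)OC1(C)C | starting material
16 | 4''-(4,4,5,5-tetramethyl-1,3,2-dioxaborolan-2-yl) tridepside, bis(methoxymethyl) ether, tert-butyl ester | COCOc1cc(B2OC(C)(C)C(C)(C)O2)cc(C)c1C(=O)Oc1cc(C)c(C(=O)Oc2cc(C)c(C(=O)OC(C)(C)C)c(OC)c2)c(OCOC)c1 | intermediate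
17 | 4''-hydroxy tridepside, bis(methoxymethyl) ether, tert-butyl ester | COCOc1cc(O)cc(C)c1C(=O)Oc1cc(C)c(C(=O)Oc2cc(C)c(C(=O)OC(C)(C)C)c(OC)c2)c(OCOC)c1 | intermediate
18 | 4-{[4-{[2,4-dihydroxy-6-methylbenzoyl]oxy}-2-hydroxy-6-methylbenzoyl]oxy}-2-methoxy-6-methylbenzoic acid | COc1cc(OC(=O)c2c(C)cc(OC(=O)c3c(C)cc(O)cc3O)cc2O)cc(C)c1C(=O)O | target

**Step count**

Total steps: 14. Longest linear sequence: 10 steps (steps 1, 2, 3, 4, 5, 8, 9, 12, 13, 14).

**Steps most likely to fail**

Step 13. C–H activation may stall on a substrate this crowded with ester and acetal oxygens. Alternatively, the depside esters may be cleaved during the oxidation, either by attack of hydroperoxide or by elimination from the newly formed para-phenoxide of ring A. The fallback abandons the late C–H oxygenation and carries the C4'' oxygen in from the start. It sets out from acid 8 and phenol 10: Steglich esterification (DCC, DMAP, CH2Cl2) should give the 4''-O-benzyl tridepside bis(methoxymethyl) ether tert-butyl ester F1, and hydrogenolysis of F1 (H2, 10% Pd/C, EtOAc) removes the benzyl group and comes back to the route at 17.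

Step 12. Acyl transfer from the di-ortho-substituted carboxyl of 13 to the ester-deactivated phenol of 10 may be slow enough for the O-acylisourea to rearrange to the unreactive N-acylurea. The fallback replaces in-situ carbodiimide activation by a discrete, isolable acyl electrophile. It sets out from 13: cyanuric fluoride and pyridine in CH2Cl2 at −10 °C should give 2-(methoxymethoxy)-6-methylbenzoyl fluoride F2, which is small, neutral and compatible with the acetal. F2 with phenol 10 and Cs2CO3 in MeCN at rt should form the ester and come back to the route at 14.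

Step 14. The tert-butyl and methoxymethyl cations, or the formaldehyde set free, may be captured by the electron-rich ring A, and cleavage of three groups at once may be incomplete. The fallback splits the deprotection into two cation-poor stages and sets out from 17. TMSOTf with 2,2'-bipyridyl in CH2Cl2 at 0 °C, then water, should remove both methoxymethyl ethers; the methoxymethyl fragment is captured on the bipyridyl nitrogen instead of leaving as a free cation. This gives tert-butyl 4-{[4-{[2,4-dihydroxy-6-methylbenzoyl]oxy}-2-hydroxy-6-methylbenzoyl]oxy}-2-methoxy-6-methylbenzoate F3. Aqueous 85% H3PO4 in toluene should then cleave the tert-butyl ester of F3 with loss of isobutene and come back to the route at 18. Should the tert-butyl ester already fall in the first stage, the material converges on 18 as well.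

**Further compounds**

F1 | step 13 | 4''-O-benzyl tridepside, bis(methoxymethyl) ether, tert-butyl ester | COCOc1cc(OCc2ccccc2)cc(C)c1C(=O)Oc1cc(C)c(C(=O)Oc2cc(C)c(C(=O)OC(C)(C)C)c(OC)c2)c(OCOC)c1
F2 | step 12 | 2-(methoxymethoxy)-6-methylbenzoyl fluoride | COCOc1cccc(C)c1C(F)=O
F3 | step 14 | tert-butyl 4-{[4-{[2,4-dihydroxy-6-methylbenzoyl]oxy}-2-hydroxy-6-methylbenzoyl]oxy}-2-methoxy-6-methylbenzoate | COc1cc(OC(=O)c2c(C)cc(OC(=O)c3c(C)cc(O)cc3O)cc2O)cc(C)c1C(=O)OC(C)(C)C
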